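**Plan**

1. Longipinane numbering is used: C1 ketone, C2 CH2, C3 CHMe, C4 and C11 the cyclobutane bridgeheads, C5 (CH) and C10 (C–Me) the two one-carbon bridges, C6 CMe2, C7–C9 the three acyloxy carbons. Retrosynthesis removes the angelates one at a time (C9 ester, C7 ester, then the C8 ester with the C7 hydroxyl back to a 7,8-epoxide), then the C3 methyl (cuprate on a C2=C3 enone), then the cyclobutane bond C5–C11 (oxidative enolate coupling, C5 carrying a temporary carboxyl), and finally C7–C8 and C4–C5 together.
2. The enabling feature is that C5–C6(Me2)–C7(O) is the ring-opened form of a 2-silyloxy-3,3-dimethylcyclopropanecarboxylate (C7 oxygen as donor, a removable carboxyl on C5 as acceptor, C6 the gem-dimethyl carbon), while C8=C9(O)–C10=C4 is the 2-silyloxydiene of a 1-acetylcyclohexene. Opening the cyclopropane across this diene closes the seven-membered ring C4–C5–C6–C7–C8–C9–C10.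
3. The carboxyl is esterified to the C1 hydroxyl of the cyclohexene, so the event is intramolecular. The ester becomes a temporary lactone bridge (C5–CO–O–C1) that is later hydrolysed (C1–OH then becomes the ketone) and decarboxylated.
4. Forward order: cyclohexane ring (from cyclohexenone), then seven-membered ring plus lactone (step 10), then C10 methyl and C9 alcohol, then cyclobutane (C5–C11), then C3 methyl, then the 7,8-epoxide, which angelic acid opens at C8, then the C7 and the C9 angelates in turn.
5. Stereochemistry: one stereocentre (C1–OH) is set by CuCl/bisphosphine-catalysed asymmetric borylation; it fixes C4 through the tether and is later oxidised away. C10 (methylation anti to C5), C9 (Luche reduction), C7/C8 (epoxide anti to C9–OTBS, opening by angelate with inversion at C8) and C3 (cuprate anti to the C10 methyl) follow by substrate control; C5 and C11 are fixed by ring constraint.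

Key step: step 10

Remark (assumption): the cyclopropane stereocentres of 4, 5, 14 and 15 and C7 of 16 and 17 are carried as mixtures because they are erased in steps 10 and 11; C5 of 16–23 is drawn as the bridged lactone requires and is re-set in step 16.

**Route**

Step 1
Reactants: 1 isobutyraldehyde
Product: 2 tert-butyldimethyl[(2-methylprop-1-en-1-yl)oxy]silane
Conditions: TBSOTf, Et3N, CH2Cl2, 0 °C to rt
Reagents that add atoms: tert-butyldimethylsilyl triflate (CC(C)(C)[Si](C)(C)OS(=O)(=O)C(F)(F)F)
Why: Soft enolisation and O-silylation of an aldehyde with a silyl triflate and an amine base should give the silyl enol ether; no stereocentre is formed.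

Step 2
Reactants: 2 tert-butyldimethyl[(2-methylprop-1-en-1-yl)oxy]silane; 3 benzyl diazoacetate
Product: 4 benzyl 2-[(tert-butyldimethylsilyl)oxy]-3,3-dimethylcyclopropane-1-carboxylate (racemic cis/trans mixture)
Conditions: Rh2(OAc)4 (1 mol %), CH2Cl2, slow addition of 3, rt
Reagents that add atoms: none
Why: Cyclopropanation of the electron-rich silyl enol ether by the carbenoid formed from the diazo ester and Rh2(OAc)4 should give the donor–acceptor cyclopropane; both new stereocentres are erased in step 10, so the mixture is carried on.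

Step 3
Reactants: 4 benzyl 2-[(tert-butyldimethylsilyl)oxy]-3,3-dimethylcyclopropane-1-carboxylate
Product: 5 2-[(tert-butyldimethylsilyl)oxy]-3,3-dimethylcyclopropane-1-carboxylic acid (isomer mixture)
Conditions: H2 (1 atm), Pd on carbon (10 wt % Pd), EtOAc, rt
Reagents that add atoms: none
Why: Hydrogenolysis of the benzyl ester under neutral conditions should free the acid without opening the acid- and fluoride-sensitive silyloxycyclopropane.

Step 4
Reactants: 6 cyclohex-2-en-1-one
Product: 8 (S)-3-hydroxycyclohexan-1-one, via (S)-3-borylcyclohexanone pinacol ester 7 (not isolated)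
Conditions: CuCl (3 mol %), NaOtBu (6 mol %), (R,R)-QuinoxP* (3 mol %; ligand enantiomer chosen to deliver the S boronate), B2pin2, MeOH (2 equiv), THF, rt; then NaBO3·4H2O, THF/H2O, rt
Reagents that add atoms: bis(pinacolato)diboron (CC1(C)OB(B2OC(C)(C)C(C)(C)O2)OC1(C)C); sodium perborate ([Na+].[O-]OB=O)
Why: CuCl-catalysed asymmetric conjugate borylation of the enone with a chiral bisphosphine should set the only catalyst-derived stereocentre, and perborate oxidation of the C–B bond proceeds with retention.

Step 5
Reactants: 8 (S)-3-hydroxycyclohexan-1-one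
Product: 9 (S)-3-[(tert-butyldimethylsilyl)oxy]cyclohexan-1-one
Conditions: TBSCl, imidazole, DMF, 0 °C to rt
Reagents that add atoms: tert-butyldimethylsilyl chloride (CC(C)(C)[Si](C)(C)Cl)
Why: Standard silylation protects the β-hydroxy ketone against elimination during enolate chemistry; the stereocentre is untouched.

Step 6
Reactants: 9 (S)-3-[(tert-butyldimethylsilyl)oxy]cyclohexan-1-one
Product: 10 (S)-5-[(tert-butyldimethylsilyl)oxy]cyclohex-1-en-1-yl trifluoromethanesulfonate
Conditions: LDA, THF, −78 °C; then PhNTf2, −78 to 0 °C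
Reagents that add atoms: N-phenylbis(trifluoromethanesulfonimide) (O=S(=O)(N(c1ccccc1)S(=O)(=O)C(F)(F)F)C(F)(F)F)
Why: Kinetic deprotonation should occur at the CH2 remote from the silyloxy group (less hindered, no β-elimination), and O-triflation of this enolate gives the enol triflate with the double bond away from C1.

Step 7
Reactants: 10 (S)-5-[(tert-butyldimethylsilyl)oxy]cyclohex-1-en-1-yl trifluoromethanesulfonate
Product: 13 (S)-1-(5-hydroxycyclohex-1-en-1-yl)ethan-1-one, via ethoxydiene silyl ether 11 (not isolated), via silyl-protected methyl enone 12 (not isolated)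
Conditions: Pd(PPh3)4 (5 mol %), LiCl, tributyl(1-ethoxyvinyl)stannane, THF, 65 °C; then 2 M HCl, THF/MeOH, rt
Reagents that add atoms: tributyl(1-ethoxyvinyl)stannane (C=C(OCC)[Sn](CCCC)(CCCC)CCCC); water (O)
Why: Stille coupling of the enol triflate with an acetyl-anion equivalent followed by acid hydrolysis of the enol ether and of the silyl ether should give the hydroxy methyl enone; the C1 stereocentre is not involved.

Step 8
Reactants: 13 (S)-1-(5-hydroxycyclohex-1-en-1-yl)ethan-1-one; 5 2-[(tert-butyldimethylsilyl)oxy]-3,3-dimethylcyclopropane-1-carboxylic acid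
Product: 14 (S)-3-acetylcyclohex-3-en-1-yl 2-[(tert-butyldimethylsilyl)oxy]-3,3-dimethylcyclopropane-1-carboxylate
Conditions: DCC, DMAP (10 mol %), CH2Cl2, 0 °C to rt
Reagents that add atoms: none
Why: Steglich esterification under near-neutral conditions should attach the cyclopropane to the C1 oxygen as an ester tether without opening it.

Step 9
Reactants: 14 (S)-3-acetylcyclohex-3-en-1-yl 2-[(tert-butyldimethylsilyl)oxy]-3,3-dimethylcyclopropane-1-carboxylate
Product: 15 (S)-3-[1-(triethylsilyloxy)vinyl]cyclohex-3-en-1-yl 2-[(tert-butyldimethylsilyl)oxy]-3,3-dimethylcyclopropane-1-carboxylate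
Conditions: LiHMDS, THF, −78 °C; then TESCl, −78 °C
Reagents that add atoms: chlorotriethylsilane (CC[Si](Cl)(CC)CC)
Why: Kinetic enolisation of the methyl ketone with LiHMDS (too weak to deprotonate the cyclopropane ester) and O-silylation should give the cross-conjugated 2-silyloxydiene.

Step 10
Reactants: 15 (S)-3-[1-(triethylsilyloxy)vinyl]cyclohex-3-en-1-yl 2-[(tert-butyldimethylsilyl)oxy]-3,3-dimethylcyclopropane-1-carboxylate
Product: 16 tetracyclic bridged lactone (seven-membered ring closed; C5–CO–O–C1 lactone; C7 OTBS; C9 OTES enol ether)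
Conditions: TESOTf (20 mol %), 2,6-di-tert-butyl-4-methylpyridine (25 mol %), CH2Cl2 (0.005 M), −78 to −20 °C; Et3N quench
Reagents that add atoms: none
Why: Proposed new method: TESOTf silylates the ester carbonyl of the silyloxycyclopropane, whose C5–C7 bond then heterolyses (strain release, push from the C7 silyloxy donor and pull from the C5 carboxyl acceptor) to a 1,3-zwitterion, a C7 silyl oxocarbenium ion and a C5 ketene silyl acetal; the terminal CH2 (C8) of the 2-silyloxydiene adds to C7 (Mukaiyama-type addition, forming C7–C8) and the silylated enone so formed is closed by Mukaiyama–Michael addition of C5 to C4 (forming C4–C5), which returns the silyl cation. The closest known reaction types are the Lewis-acid-catalysed formal (4+3) annulation of donor–acceptor cyclopropane diesters with 2-silyloxy-1,3-dienes and the silyl-triflate-triggered formal (3+2) cycloadditions of 2-alkoxy- or 2-silyloxycyclopropane monoesters; not yet shown are the silyloxy/monoester cyclopropane in the (4+3) mode and the ester tether. The seven-membered carbocycle (C4–C5–C6–C7–C8–C9–C10) is closed by the second bond in a 7-endo-trig Michael mode, and the same bond closes the bridged seven-membered lactone across C1 and C4 of the cyclohexane, the first bond having been made within the tether at high dilution. C4 is set by the C1 ester tether (C5 can reach C4 only on the face of the C1 oxygen), C5 is fixed by the bicyclic lactone, and C7 is not controlled and is erased in step 11. The step needs C8 rather than C10 to attack C7 and 1,4- rather than 1,2-addition to the enone (seven- versus five-membered ring): only C8 is nucleophilic in the cross-conjugated silyl dienol ether, and the soft ketene acetal together with the fully substituted, hindered C9 favours the Michael closure.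

Step 11
Reactants: 16 tetracyclic bridged lactone (C7 OTBS; C9 OTES enol ether)
Product: 18 cycloheptenone lactone (C9 ketone; C7=C8; C10 methyl), via C10-methylated β-silyloxy ketone 17 (not isolated)
Conditions: anhydrous BnMe3NF, MeI, 4 Å MS, THF, −78 to −20 °C; volatiles removed; then DBU, toluene, 60 °C
Reagents that add atoms: iodomethane (CI)
Why: Fluoride cleaves the enol silane regiospecifically and the ammonium enolate is C-methylated at C10 from the face opposite the C4–C5 bond and the lactone bridge (cis ring fusion, methyl cis to C4–H); E1cB loss of silanolate from the β-silyloxy ketone then gives the non-enolisable cycloheptenone.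

Step 12
Reactants: 18 cycloheptenone lactone
Product: 19 C9 allylic alcohol lactone
Conditions: NaBH4, CeCl3·7H2O, MeOH, −78 to −40 °C
Reagents that add atoms: none
Why: Luche 1,2-reduction of the enone; hydride should attack C9 from the face of C4–H, the other face being shielded by C11 and the lactone bridge, which places the C9 hydroxyl on the C11 side.

Step 13
Reactants: 19 C9 allylic alcohol lactone
Product: 20 C9 TBS ether lactone
Conditions: TBSOTf, 2,6-lutidine, CH2Cl2, −78 to 0 °C
Reagents that add atoms: tert-butyldimethylsilyl triflate (CC(C)(C)[Si](C)(C)OS(=O)(=O)C(F)(F)F)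
Why: Silylation of the hindered allylic alcohol with a silyl triflate protects C9–OH and provides the bulky group that later directs the epoxidation.

Step 14
Reactants: 20 C9 TBS ether lactone
Product: 21 hydroxy acid (C1 OH; C5 CO2H)
Conditions: LiOH·H2O, THF/MeOH/H2O, 50 °C; then 1 M HCl to pH 4
Reagents that add atoms: lithium hydroxide ([Li+].[OH-])
Why: Saponification of the bridged seven-membered lactone (which does not re-close) releases the C1 alcohol and the C5 carboxylic acid; no stereocentre is touched.

Step 15
Reactants: 21 hydroxy acid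
Product: 23 cyclohexenone acid (C1 ketone; C2=C3), via saturated keto acid 22 (not isolated)
Conditions: 2-iodoxybenzoic acid (IBX, 4 equiv), DMSO, rt then 75 °C
Reagents that add atoms: none
Why: IBX oxidation of the alcohol followed by IBX dehydrogenation of the ketone; the enone can form only toward C2–C3 because C10 is quaternary.

Step 16
Reactants: 23 cyclohexenone acid
Product: 24 tricyclic enone acid (cyclobutane closed; C5 CO2H)
Conditions: LDA (3.5 equiv), THF/DMPU, −78 to 0 °C; then Fe(acac)3 (2.5 equiv), −78 °C to rt; 1 M HCl work-up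
Reagents that add atoms: none
Why: Intramolecular oxidative enolate coupling of the kinetic cross-conjugated enolate (C11, the only sp3 α-carbon of the enone) with the carboxylate enediolate (C5) should close the cyclobutane; C5 and C11 can adopt only the configuration of the bicyclo[3.1.1]heptenone.

Step 17
Reactants: 24 tricyclic enone acid
Product: 25 tricyclic enone (C5 H)
Conditions: 9-mesityl-10-methylacridinium tetrafluoroborate (5 mol %), PhSSPh (10 mol %), iPr2NEt (20 mol %), CF3CH2OH, 450 nm LEDs, rt
Reagents that add atoms: none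
Why: Photoredox hydrodecarboxylation (carboxylate oxidation, loss of CO2, hydrogen-atom transfer from thiol) removes the temporary carboxyl; the tertiary cyclobutyl radical at C5 can take up hydrogen in only one position.

Step 18
Reactants: 25 tricyclic enone
Product: 26 C3-methyl ketone (C7=C8; C9 OTBS)
Conditions: Me2CuLi (from CuI and MeLi), Et2O, −78 to −30 °C; aq. NH4Cl
Reagents that add atoms: lithium dimethylcuprate ([Li+].C[Cu-]C)
Why: Cuprate conjugate addition to the verbenone-type enone should occur from the face of the C5–H bridge, anti to the methyl-bearing C10 bridge, setting C3 with the methyl syn to C5.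

Step 19
Reactants: 26 C3-methyl ketone
Product: 27 7,8-epoxide (epoxide anti to C9 OTBS)
Conditions: dimethyldioxirane, acetone/CH2Cl2, 0 °C
Reagents that add atoms: dimethyldioxirane (CC1(C)OO1)
Why: Epoxidation of the cis alkene should occur anti to the bulky allylic C9 silyloxy group; the neutral dioxirane avoids Baeyer–Villiger oxidation of the ketone.

Step 20
Reactants: 27 7,8-epoxide; 28 angelic acid
Product: 29 8-angeloyloxy-7-hydroxy-9-[(tert-butyldimethylsilyl)oxy]longipinan-1-one
Conditions: 28 (4 equiv), Cs2CO3 (1 equiv), DMF, 70 °C; aq. NH4Cl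
Reagents that add atoms: none
Why: Epoxide opening by the buffered cesium carboxylate (SN2) should occur at C8 with inversion because C7 is neopentyl (next to C6), which places the C8 oxygen cis to the C9 oxygen and trans to the retained C7 hydroxyl; a 1,2-acyl shift to C7 would be harmless because both positions carry angelate after step 21.

Step 21
Reactants: 29 8-angeloyloxy-7-hydroxy-9-[(tert-butyldimethylsilyl)oxy]longipinan-1-one; 28 angelic acid
Product: 30 7,8-bis(angeloyloxy)-9-[(tert-butyldimethylsilyl)oxy]longipinan-1-one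
Conditions: 28 (3 equiv), 2,4,6-trichlorobenzoyl chloride (3 equiv), Et3N, toluene, rt, 2 h; then 29, toluene, 80 °C (no DMAP)
Reagents that add atoms: none
Why: Yamaguchi-type acylation with the preformed mixed anhydride of angelic acid in the absence of a nucleophilic catalyst should esterify the neopentyl C7 hydroxyl without Z-to-E isomerisation; no stereocentre changes.

Step 22
Reactants: 30 7,8-bis(angeloyloxy)-9-[(tert-butyldimethylsilyl)oxy]longipinan-1-one
Product: 31 7,8-bis(angeloyloxy)-9-hydroxylongipinan-1-one
Conditions: 48 % aq. HF, MeCN, rt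
Reagents that add atoms: none
Why: Acidic fluoride cleavage of the silyl ether frees the C9 hydroxyl while the medium suppresses base-induced ester cleavage; an acyl shift from C8 to C9 would lead to the same triester in step 23.

Step 23
Reactants: 31 7,8-bis(angeloyloxy)-9-hydroxylongipinan-1-one; 28 angelic acid
Product: 32 CNP0138097.1 (7,8,9-tris[(Z)-2-methylbut-2-enoyloxy]longipinan-1-one)
Conditions: 28 (3 equiv), 2,4,6-trichlorobenzoyl chloride (3 equiv), Et3N, toluene, rt, 2 h; then 31, toluene, 80 °C (no DMAP)
Reagents that add atoms: none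
Why: Yamaguchi-type acylation with the preformed mixed anhydride of angelic acid without a nucleophilic catalyst should esterify the last hindered secondary hydroxyl (C9) without Z-to-E isomerisation; no stereocentre changes.

**Compound list**

1 | isobutyraldehyde | CC(C)C=O | starting material
2 | tert-butyldimethyl[(2-methylprop-1-en-1-yl)oxy]silane | CC(C)=CO[Si](C)(C)C(C)(C)C | intermediate
3 | benzyl diazoacetate | [N-]=[N+]=CC(=O)OCc1ccccc1 | starting material
4 | benzyl 2-[(tert-butyldimethylsilyl)oxy]-3,3-dimethylcyclopropane-1-carboxylate (racemic, cis/trans mixture) | CC1(C)C(O[Si](C)(C)C(C)(C)C)C1C(=O)OCc1ccccc1 | intermediate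
5 | 2-[(tert-butyldimethylsilyl)oxy]-3,3-dimethylcyclopropane-1-carboxylic acid (isomer mixture) | CC1(C)C(O[Si](C)(C)C(C)(C)C)C1C(=O)O | intermediate
6 | cyclohex-2-en-1-one | O=C1C=CCCC1 | starting material
7 | (S)-3-(4,4,5,5-tetramethyl-1,3,2-dioxaborolan-2-yl)cyclohexan-1-one | O=C1CCC[C@H](B2OC(C)(C)C(C)(C)O2)C1 | intermediate
8 | (S)-3-hydroxycyclohexan-1-one | O=C1CCC[C@H](O)C1 | intermediate
9 | (S)-3-[(tert-butyldimethylsilyl)oxy]cyclohexan-1-one | O=C1CCC[C@H](O[Si](C)(C)C(C)(C)C)C1 | intermediate
10 | (S)-5-[(tert-butyldimethylsilyl)oxy]cyclohex-1-en-1-yl trifluoromethanesulfonate | O=S(=O)(OC1=CCC[C@H](O[Si](C)(C)C(C)(C)C)C1)C(F)(F)F | intermediate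
11 | (S)-tert-butyl{[3-(1-ethoxyvinyl)cyclohex-3-en-1-yl]oxy}dimethylsilane | C=C(OCC)C1=CCC[C@H](O[Si](C)(C)C(C)(C)C)C1 | intermediate
12 | (S)-1-{5-[(tert-butyldimethylsilyl)oxy]cyclohex-1-en-1-yl}ethan-1-one | CC(=O)C1=CCC[C@H](O[Si](C)(C)C(C)(C)C)C1 | intermediate
13 | (S)-1-(5-hydroxycyclohex-1-en-1-yl)ethan-1-one | CC(=O)C1=CCC[C@H](O)C1 | intermediate
14 | (S)-3-acetylcyclohex-3-en-1-yl 2-[(tert-butyldimethylsilyl)oxy]-3,3-dimethylcyclopropane-1-carboxylate (cyclopropane isomer mixture) | CC(=O)C1=CCC[C@H](OC(=O)C2C(O[Si](C)(C)C(C)(C)C)C2(C)C)C1 | intermediate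
15 | (S)-3-[1-(triethylsilyloxy)vinyl]cyclohex-3-en-1-yl 2-[(tert-butyldimethylsilyl)oxy]-3,3-dimethylcyclopropane-1-carboxylate | C=C(O[Si](CC)(CC)CC)C1=CCC[C@H](OC(=O)C2C(O[Si](C)(C)C(C)(C)C)C2(C)C)C1 | intermediate
16 | tetracyclic bridged lactone: seven-membered ring C4–C10 fused to the cyclohexane at C4–C10, lactone C5–CO–O–C1 (C1–O cis to the C4–C5 bond), C7 OTBS (both epimers), C9(OTES)=C10 enol ether | C1C(O[Si](C)(C)C(C)(C)C)C(C)(C)[C@@H]2C(=O)O[C@H]3CC[C@@H]2C(C3)=C1O[Si](CC)(CC)CC | intermediate
17 | C10-methylated β-silyloxy ketone lactone (C9 ketone, C10 methyl cis to C4–H, C7 OTBS both epimers) | C1C(O[Si](C)(C)C(C)(C)C)C(C)(C)[C@@H]2C(=O)O[C@H]3CC[C@@H]2[C@](C)(C3)C1=O | intermediate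
18 | cycloheptenone lactone (C9 ketone, C7=C8, C10 methyl) | C1=CC(C)(C)[C@@H]2C(=O)O[C@H]3CC[C@@H]2[C@](C)(C3)C1=O | intermediate
19 | C9 allylic alcohol lactone (C9–OH on the C11 side) | C1=CC(C)(C)[C@@H]2C(=O)O[C@H]3CC[C@@H]2[C@](C)(C3)[C@@H]1O | intermediate
20 | C9 TBS ether lactone | C1=CC(C)(C)[C@@H]2C(=O)O[C@H]3CC[C@@H]2[C@](C)(C3)[C@@H]1O[Si](C)(C)C(C)(C)C | intermediate
21 | hydroxy acid (C1–OH, C5–CO2H, C7=C8, C9 OTBS; cis-fused six/seven-membered bicycle) | C1=CC(C)(C)[C@H](C(=O)O)[C@@H]2CC[C@H](O)C[C@]2(C)[C@@H]1O[Si](C)(C)C(C)(C)C | intermediate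
22 | saturated keto acid (C1 ketone) | C1=CC(C)(C)[C@H](C(=O)O)[C@@H]2CCC(=O)C[C@]2(C)[C@@H]1O[Si](C)(C)C(C)(C)C | intermediate
23 | cyclohexenone acid (C1 ketone, C2=C3) | C1=CC(C)(C)[C@H](C(=O)O)[C@@H]2C=CC(=O)C[C@]2(C)[C@@H]1O[Si](C)(C)C(C)(C)C | intermediate
24 | tricyclic enone acid (longipina-2,7-dien-1-one skeleton, C5 CO2H, C9 OTBS) | C1=CC(C)(C)[C@@]2(C(=O)O)[C@@H]3C=CC(=O)[C@H]2[C@]3(C)[C@@H]1O[Si](C)(C)C(C)(C)C | intermediate
25 | tricyclic enone (C5 H, C2=C3, C7=C8, C9 OTBS) | C1=CC(C)(C)[C@H]2[C@@H]3C=CC(=O)[C@H]2[C@]3(C)[C@@H]1O[Si](C)(C)C(C)(C)C | intermediate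
26 | C3-methyl ketone (C3 methyl syn to the C5 bridge; C7=C8; C9 OTBS) | C1=CC(C)(C)[C@H]2[C@@H]3[C@H](C)CC(=O)[C@H]2[C@]3(C)[C@@H]1O[Si](C)(C)C(C)(C)C | intermediate
27 | 7,8-epoxide (epoxide oxygen on the C4 side, anti to C9 OTBS) | O1[C@H]2[C@@H]1C(C)(C)[C@H]3[C@@H]4[C@H](C)CC(=O)[C@H]3[C@]4(C)[C@@H]2O[Si](C)(C)C(C)(C)C | intermediate
28 | angelic acid, (Z)-2-methylbut-2-enoic acid | C/C=C(/C)C(=O)O | starting material
29 | 8-angeloyloxy-7-hydroxy-9-[(tert-butyldimethylsilyl)oxy]longipinan-1-one (C7–OH on the C4 side; C8–O and C9–O on the C11 side) | C/C=C(/C)C(=O)O[C@@H]1[C@@H](O)C(C)(C)[C@H]2[C@@H]3[C@H](C)CC(=O)[C@H]2[C@]3(C)[C@@H]1O[Si](C)(C)C(C)(C)C | intermediate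
30 | 7,8-bis(angeloyloxy)-9-[(tert-butyldimethylsilyl)oxy]longipinan-1-one | C/C=C(/C)C(=O)O[C@@H]1[C@@H](OC(=O)/C(C)=C\C)C(C)(C)[C@H]2[C@@H]3[C@H](C)CC(=O)[C@H]2[C@]3(C)[C@@H]1O[Si](C)(C)C(C)(C)C | intermediate
31 | 7,8-bis(angeloyloxy)-9-hydroxylongipinan-1-one | C/C=C(/C)C(=O)O[C@@H]1[C@@H](OC(=O)/C(C)=C\C)C(C)(C)[C@H]2[C@@H]3[C@H](C)CC(=O)[C@H]2[C@]3(C)[C@@H]1O | intermediate
32 | CNP0138097.1, 7,8,9-tris[(Z)-2-methylbut-2-enoyloxy]longipinan-1-one | C/C=C(/C)C(=O)O[C@@H]1[C@@H](OC(=O)/C(C)=C\C)C(C)(C)[C@H]2[C@@H]3[C@H](C)CC(=O)[C@H]2[C@]3(C)[C@@H]1OC(=O)/C(C)=C\C | target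

**Count and risks**

Total step count: 23. Longest linear sequence: 20 steps (steps 4–23, from cyclohex-2-en-1-one); steps 1–3 make the cyclopropane acid.

Steps most likely to fail:

1. Step 10 (Proposed new method). The first bond must form across a ten-membered array, so intermolecular oligomerisation, closure by 1,2-addition to the five-membered ring, or premature loss of the silyl groups may take over. The fallback sets out from 14 and uses known reactions stepwise. Anhydrous CsF with benzyltriethylammonium chloride in DMF opens the silyloxycyclopropane to the ester enolate, which adds intramolecularly to the enone on the face of the C1 oxygen (fluoride-induced ring opening and Michael addition of silyloxycyclopropane esters) to give the bridged lactone keto aldehyde F1. Intramolecular aldol condensation of the methyl ketone onto the C7 aldehyde (KOtBu, t-BuOH; the alternative aldol through C10 cannot dehydrate and is reversible) gives the unmethylated cycloheptenone lactone F2. Kinetic deprotonation at C10 (LDA, THF, −78 °C) and MeI then return the route at 18.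

2. Step 16. α-Deprotonation of the hindered carboxylate may be incomplete, and intermolecular coupling or over-oxidation may compete with closure of the strained ring. The fallback sets out from 23 and makes the C5 radical by decarboxylation instead. The acid is converted with N-hydroxyphthalimide, DIC and DMAP into the redox-active ester F3, and TMSOTf/Et3N at −78 °C gives the silyl dienol ether F4. Irradiation with Ru(bpy)3(PF6)2 and blue LEDs (decarboxylative alkylation of silyl enol ethers with redox-active esters, known intermolecularly) lets the C5 radical add to C11 of the silyloxydiene, and oxidation of the silyloxyallyl radical restores the enone. The fallback comes back at 25 and makes step 17 unnecessary.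

3. Step 20. The bulky carboxylate must attack C8 next to the C9 silyloxy group, so the opening may be slow or go in part at C7, and prolonged heating may isomerise the angeloyl group from Z to E. The fallback sets out from 27 and separates ring opening from acylation. Acid-catalysed hydrolysis (HClO4, 10 mol %, THF/H2O 3:1, rt), in which the small nucleophile water attacks C8 with inversion, gives the C9-silylated 7,8-diol F5. Desilylation with 48 % aq. HF in MeCN gives the 7,8,9-triol F6. Exhaustive acylation of the three hydroxyls with the mixed anhydride preformed from 28 and 2,4,6-trichlorobenzoyl chloride (Et3N, toluene, 80 °C, no DMAP; three equivalents of 28 are incorporated) comes back at 32 and makes steps 21 to 23 unnecessary.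

Further compounds
F1 | step 10 | bridged lactone keto aldehyde (C4–C5 bond formed; C7 aldehyde; C9 methyl ketone; C10–H) | O=CC(C)(C)[C@@H]2C(=O)O[C@H]3CC[C@@H]2C(C3)C(C)=O
F2 | step 10 | cycloheptenone lactone lacking the C10 methyl group | C1=CC(C)(C)[C@@H]2C(=O)O[C@H]3CC[C@@H]2C(C3)C1=O
F3 | step 16 | N-hydroxyphthalimide ester of 23 | C1=CC(C)(C)[C@H](C(=O)ON4C(=O)c5ccccc5C4=O)[C@@H]2C=CC(=O)C[C@]2(C)[C@@H]1O[Si](C)(C)C(C)(C)C
F4 | step 16 | trimethylsilyl dienol ether of F3 | C1=CC(C)(C)[C@H](C(=O)ON4C(=O)c5ccccc5C4=O)[C@@H]2C=CC(O[Si](C)(C)C)=C[C@]2(C)[C@@H]1O[Si](C)(C)C(C)(C)C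
F5 | step 20 | 7,8-dihydroxy-9-[(tert-butyldimethylsilyl)oxy]longipinan-1-one (C7–OH on the C4 side; C8–OH on the C11 side) | O[C@@H]1[C@@H](O)C(C)(C)[C@H]2[C@@H]3[C@H](C)CC(=O)[C@H]2[C@]3(C)[C@@H]1O[Si](C)(C)C(C)(C)C
F6 | step 20 | 7,8,9-trihydroxylongipinan-1-one | O[C@@H]1[C@@H](O)C(C)(C)[C@H]2[C@@H]3[C@H](C)CC(=O)[C@H]2[C@]3(C)[C@@H]1O
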